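**Retrosynthetic overview**
- The pyran ring is closed last (O2–C3) by gold-catalysed 6-endo cycloisomerisation of an ynenone that carries the C1 hydroxymethyl group; the C8 acetate is already in place.
- The carbocycle is recognised as a ring-opened 7-oxanorbornene: the C4a=C5–C6(=O)–C7(OH) γ-hydroxy-enone places the tertiary C7 oxygen 1,4 to the enone β-carbon C4a, so C4a, C5, C6, C7 and the C7 oxygen are the five ring atoms of a 3-methoxyfuran.
- Key disconnection: C4a–C8a and C7–C8, by a catalytic enantioselective Diels–Alder dearomatisation of a 5-alkynyl-3-methoxy-2-methylfuran with an (E)-3-acetoxyacryloyl oxazolidinone (C8=C8a, C1 as the imide carbonyl).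
- The furan comes from commercial methyl tetronate and a lithiated dienyne; the dienyne comes from (S)-2-methylbutan-1-ol (Wittig, then Horner–Wadsworth–Emmons).
- Ring order: furan (sacrificial arene) → carbocycle as the oxa-bridged bicycle (bridge opened afterwards to enone and C7–OH) → pyran.

Key step: step 8

Remark: locants C1–C8a are those of the 1H-isochromene skeleton of the target (O2 is the ring oxygen); the methylated tetronate is used as the racemate because its stereocentre becomes sp2 in the furan.

**Step 1**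
Reactants: 1 (S)-2-methylbutan-1-ol; 2 2-(triphenylphosphoranylidene)propanal
Product: 4 (2E,4S)-2,4-dimethylhex-2-enal, via (S)-2-methylbutanal 3 (not isolated)
Conditions: TEMPO (10 mol %), PhI(OAc)2, CH2Cl2, rt; then 2, CH2Cl2, 40 °C
Reagents that add atoms: none
Why: Base-free oxoammonium (TEMPO) oxidation gives the α-branched aldehyde, which the stabilised ylide traps in the same flask (Wittig reaction, E-selective) before it can racemise; the C4 stereocentre comes from 1.

**Step 2**
Reactants: 4 (2E,4S)-2,4-dimethylhex-2-enal; 5 diethyl [3-(trimethylsilyl)prop-2-yn-1-yl]phosphonate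
Product: 6 trimethyl[(3E,5E,7S)-5,7-dimethylnona-3,5-dien-1-yn-1-yl]silane
Conditions: 5, LiHMDS (LiN(SiMe3)2), THF, −78 °C; then 4, −78 °C → rt
Reagents that add atoms: none
Why: Horner–Wadsworth–Emmons olefination with the alkyne-stabilised phosphonate anion should add 1,2 to the enal and give the new disubstituted alkene with E geometry; any Z isomer would be removed by chromatography.

**Step 3**
Reactants: 6 trimethyl[(3E,5E,7S)-5,7-dimethylnona-3,5-dien-1-yn-1-yl]silane
Product: 7 (3E,5E,7S)-5,7-dimethylnona-3,5-dien-1-yne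
Conditions: K2CO3 (20 mol %), MeOH, 0 °C → rt
Reagents that add atoms: none
Why: Methanolysis of the C(sp)–Si bond (protodesilylation) is mild and leaves the diene and the allylic stereocentre untouched.

**Step 4**
Reactants: 8 4-methoxyfuran-2(5H)-one (methyl tetronate)
Product: 9 4-methoxy-5-methylfuran-2(5H)-one (racemic)
Conditions: LDA (LiN(i-Pr)2), THF, −78 °C; then MeI, −78 → −20 °C
Reagents that add atoms: iodomethane, CI
Why: γ-Deprotonation gives the aromatic 2-oxidofuran dienolate, which is alkylated at C5 (enolate alkylation of a tetronate); the new stereocentre is of no consequence.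

**Step 5**
Reactants: 7 (3E,5E,7S)-5,7-dimethylnona-3,5-dien-1-yne; 9 4-methoxy-5-methylfuran-2(5H)-one
Product: 11 5-[(3E,5E,7S)-5,7-dimethylnona-3,5-dien-1-yn-1-yl]-3-methoxy-2-methylfuran, via lactol 10 (not isolated)
Conditions: 7, n-BuLi, THF, −78 °C; anhydrous CeCl3, −78 °C; then 9, −78 → −40 °C; then MsCl, Et3N, −40 → 0 °C
Reagents that add atoms: none
Why: The weakly basic cerium acetylide should add 1,2 to the lactone carbonyl to give lactol 10, whose mesylate ionises to an oxocarbenium ion (stabilised by ring oxygen, alkyne and vinylogous methoxy group) that loses the C5 proton and aromatises (organometallic addition to a butenolide followed by dehydrative furan formation); the stereocentre of 9 is erased.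

**Step 6**
Reactants: 12 oxazolidin-2-one; 13 propiolic acid
Product: 14 3-(prop-2-ynoyl)oxazolidin-2-one
Conditions: DCC, DMAP (5 mol %), CH2Cl2, −20 → 0 °C
Reagents that add atoms: none
Why: Carbodiimide-mediated N-acylation of the oxazolidinone at low temperature avoids the unstable acid chloride and limits amine addition to the ynoyl group.

**Step 7**
Reactants: 14 3-(prop-2-ynoyl)oxazolidin-2-one
Product: 15 (E)-3-oxo-3-(2-oxooxazolidin-3-yl)prop-1-en-1-yl acetate
Conditions: AcOH (1.5 equiv), DABCO (10 mol %), CH2Cl2, 0 °C → rt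
Reagents that add atoms: acetic acid, CC(=O)O
Why: Tertiary-amine-catalysed conjugate addition of a carboxylic acid to an activated terminal alkyne (addition–elimination via the β-ammonium acrylate) should give the E enol ester.

**Step 8**
Reactants: 11 5-[(3E,5E,7S)-5,7-dimethylnona-3,5-dien-1-yn-1-yl]-3-methoxy-2-methylfuran; 15 (E)-3-oxo-3-(2-oxooxazolidin-3-yl)prop-1-en-1-yl acetate
Product: 16 3-{[(1R,4R,5R,6R)-6-acetoxy-4-[(3E,5E,7S)-5,7-dimethylnona-3,5-dien-1-yn-1-yl]-2-methoxy-1-methyl-7-oxabicyclo[2.2.1]hept-2-en-5-yl]carbonyl}oxazolidin-2-one (5-endo imide, 6-exo acetate)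
Conditions: [Cu((R,R)-t-Bu-box)](SbF6)2 (10 mol %; from CuCl2, (4R,4'R)-2,2'-(propane-2,2-diyl)bis(4-tert-butyl-4,5-dihydrooxazole) and AgSbF6), 4 Å MS, CH2Cl2, −78 → −50 °C; cold filtration through silica, used at once
Reagents that add atoms: none
Why: This is a Lewis-acid-catalysed, normal-demand, asynchronous [4+2] cycloaddition (Diels–Alder reaction) that dearomatises the furan: the 3-methoxy group makes the methyl-bearing furan carbon (future C7) the nucleophilic terminus, which bonds to the β-carbon of the chelated acrylimide (future C8), while the alkynyl-bearing terminus (future C4a) bonds to the α-carbon (future C8a). The closest known reaction type is the enantioselective Diels–Alder reaction of furans, including 3-heteroatom-substituted furans, with 3-acryloyl- and 3-(β-substituted acryloyl)oxazolidin-2-ones under bis(oxazoline)–divalent-copper or related chiral Lewis acid catalysis. The carbocycle C4a–C5–C6–C7–C8–C8a is closed by intermolecular suprafacial [4+2] addition across the furan 2,5-positions, which also creates the 7-oxabicyclo[2.2.1]heptene whose oxygen bridge later becomes the C7–OH. The E geometry of 15 fixes C8–OAc trans to the C8a carbon substituent, and the endo preference of the metal-bound imide carbonyl puts that substituent anti and the acetate syn (exo) to the oxygen bridge, which is the 7,8-cis/8,8a-trans pattern of the target with C7 set relative to C8. Absolute configuration is catalyst-controlled: in the square-planar chelate of s-cis 15 a tert-butyl group of the (R,R)-ligand shields the Re face of the α-carbon, so the furan should add to the Si face and give (7R,8R,8aR) in target numbering. The step needs regio-, endo-, facial and chemoselectivity (furan versus side-chain diene); these rest on the 3-methoxy group (para orientation and far higher nucleophilicity than the alkyne-conjugated acyclic diene), on two-point binding of the imide, and on low temperature, which holds the kinetic endo adduct against cycloreversion.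

**Step 9**
Reactants: 16 the endo imide cycloadduct
Product: 17 (1R,4S,5R,6R)-4-[(3E,5E,7S)-5,7-dimethylnona-3,5-dien-1-yn-1-yl]-5-(hydroxymethyl)-2-methoxy-1-methyl-7-oxabicyclo[2.2.1]hept-2-en-6-yl acetate
Conditions: LiBH4 (1.1 equiv), MeOH (1.1 equiv), THF, −30 → 0 °C
Reagents that add atoms: none
Why: Hydride reduction of an N-acyloxazolidinone (reductive imide cleavage) is much faster than that of a secondary acetate, so limiting LiBH4 at low temperature should reduce only C1 to the primary alcohol, while the enol ether masks the C6 ketone and the rigid exo/endo trans arrangement blocks acetyl migration; no stereocentre is touched.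

**Step 10**
Reactants: 17 the hydroxymethyl oxanorbornene acetate
Product: 19 (1R,2R,6R)-5-[(3E,5E,7S)-5,7-dimethylnona-3,5-dien-1-yn-1-yl]-2-hydroxy-6-(hydroxymethyl)-2-methyl-3-oxocyclohex-4-en-1-yl acetate, via bridged ketone 18 (not isolated)
Conditions: 0.5 M aq. HCl (cat.), THF, 0 °C; then DBU (0.3 equiv beyond the acid), CH2Cl2, 0 °C, short contact
Reagents that add atoms: water, O
Why: Acid hydrolysis of the enol ether gives β-alkoxy ketone 18, whose enolate expels the bridging oxygen from C4a (E1cB, retro-oxa-Michael; direct acid ionisation of the vinylogous ketal leads to the same product), which releases ring strain and unveils the C4a=C5 enone and the tertiary C7–OH with C7, C8 and C8a unchanged.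

**Step 11**
Reactants: 19 the hydroxymethyl ynenone
Product: 20 (7R,8R,8aR)-3-[(1E,3E,5S)-3,5-dimethylhepta-1,3-dien-1-yl]-7-hydroxy-7-methyl-6-oxo-6,7,8,8a-tetrahydro-1H-isochromen-8-yl acetate (target)
Conditions: Ph3PAuNTf2 (5 mol %), CH2Cl2, 0 °C → rt
Reagents that add atoms: none
Why: π-Acid activation of the alkyne by monovalent gold and anti attack of the primary C1 hydroxyl at the distal alkyne carbon C3 (6-endo-dig hydroalkoxylation, the cycloisomerisation used for 1H-isochromenes and azaphilone cores) is favoured because C3 is the δ-carbon of the ynenone and is dienyl-substituted, the C8 oxygen is blocked as the acetate and the C7–OH cannot reach C3; protodeauration gives the C3=C4 enol ether.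

**Compound list**
1 | (S)-2-methylbutan-1-ol | CC[C@H](C)CO | starting material
2 | 2-(triphenylphosphoranylidene)propanal | CC(C=O)=P(c1ccccc1)(c1ccccc1)c1ccccc1 | starting material
3 | (S)-2-methylbutanal (not isolated) | CC[C@H](C)C=O | intermediate
4 | (2E,4S)-2,4-dimethylhex-2-enal | CC[C@H](C)/C=C(C)/C=O | intermediate
5 | diethyl [3-(trimethylsilyl)prop-2-yn-1-yl]phosphonate | CCOP(=O)(CC#C[Si](C)(C)C)OCC | starting material
6 | trimethyl[(3E,5E,7S)-5,7-dimethylnona-3,5-dien-1-yn-1-yl]silane | CC[C@H](C)/C=C(C)/C=C/C#C[Si](C)(C)C | intermediate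
7 | (3E,5E,7S)-5,7-dimethylnona-3,5-dien-1-yne | CC[C@H](C)/C=C(C)/C=C/C#C | intermediate
8 | 4-methoxyfuran-2(5H)-one | COC1=CC(=O)OC1 | starting material
9 | 4-methoxy-5-methylfuran-2(5H)-one (racemic) | COC1=CC(=O)OC1C | intermediate
10 | 2-[(3E,5E,7S)-5,7-dimethylnona-3,5-dien-1-yn-1-yl]-4-methoxy-5-methyl-2,5-dihydrofuran-2-ol (lactol, mixture at the two ring centres, not isolated) | CC[C@H](C)/C=C(C)/C=C/C#CC1(O)C=C(OC)C(C)O1 | intermediate
11 | 5-[(3E,5E,7S)-5,7-dimethylnona-3,5-dien-1-yn-1-yl]-3-methoxy-2-methylfuran | CC[C@H](C)/C=C(C)/C=C/C#Cc1cc(OC)c(C)o1 | intermediate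
12 | oxazolidin-2-one | O=C1NCCO1 | starting material
13 | propiolic acid | C#CC(=O)O | starting material
14 | 3-(prop-2-ynoyl)oxazolidin-2-one | C#CC(=O)N1CCOC1=O | intermediate
15 | (E)-3-oxo-3-(2-oxooxazolidin-3-yl)prop-1-en-1-yl acetate | CC(=O)O/C=C/C(=O)N1CCOC1=O | intermediate
16 | 3-{[(1R,4R,5R,6R)-6-acetoxy-4-[(3E,5E,7S)-5,7-dimethylnona-3,5-dien-1-yn-1-yl]-2-methoxy-1-methyl-7-oxabicyclo[2.2.1]hept-2-en-5-yl]carbonyl}oxazolidin-2-one | CC[C@H](C)/C=C(C)/C=C/C#C[C@]12C=C(OC)[C@](C)(O1)[C@H](OC(C)=O)[C@H]2C(=O)N3CCOC3=O | intermediate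
17 | (1R,4S,5R,6R)-4-[(3E,5E,7S)-5,7-dimethylnona-3,5-dien-1-yn-1-yl]-5-(hydroxymethyl)-2-methoxy-1-methyl-7-oxabicyclo[2.2.1]hept-2-en-6-yl acetate | CC[C@H](C)/C=C(C)/C=C/C#C[C@]12C=C(OC)[C@](C)(O1)[C@H](OC(C)=O)[C@H]2CO | intermediate
18 | (1R,4R,5R,6R)-4-[(3E,5E,7S)-5,7-dimethylnona-3,5-dien-1-yn-1-yl]-5-(hydroxymethyl)-1-methyl-2-oxo-7-oxabicyclo[2.2.1]heptan-6-yl acetate (bridged ketone, not isolated) | CC[C@H](C)/C=C(C)/C=C/C#C[C@]12CC(=O)[C@](C)(O1)[C@H](OC(C)=O)[C@H]2CO | intermediate
19 | (1R,2R,6R)-5-[(3E,5E,7S)-5,7-dimethylnona-3,5-dien-1-yn-1-yl]-2-hydroxy-6-(hydroxymethyl)-2-methyl-3-oxocyclohex-4-en-1-yl acetate | CC[C@H](C)/C=C(C)/C=C/C#CC1=CC(=O)[C@](C)(O)[C@H](OC(C)=O)[C@H]1CO | intermediate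
20 | (7R,8R,8aR)-3-[(1E,3E,5S)-3,5-dimethylhepta-1,3-dien-1-yl]-7-hydroxy-7-methyl-6-oxo-6,7,8,8a-tetrahydro-1H-isochromen-8-yl acetate | CC[C@H](C)/C=C(C)/C=C/C1=CC2=CC(=O)[C@](C)(O)[C@H](OC(C)=O)[C@H]2CO1 | target

**Step count and risks**
Total step count: 11. Longest linear sequence: 8 steps (steps 1, 2, 3, 5, 8, 9, 10, 11, from 1).

Steps most likely to fail:

1. Step 8. The cycloaddition may give poor endo or facial selectivity on this tetrasubstituted furan, or may go stepwise (conjugate addition, then loss of acetate or Lewis-acid opening and aromatisation of the adduct). Fallback: stereocontrol is moved from the catalyst to a covalently bound auxiliary. The fallback sets out from 13 and 11. Propiolic acid 13 is coupled (DCC) with commercial (S)-4-benzyloxazolidin-2-one to give (S)-4-benzyl-3-(prop-2-ynoyl)oxazolidin-2-one F1. Acetic acid is added under DABCO catalysis to give (E)-3-[(S)-4-benzyl-2-oxooxazolidin-3-yl]-3-oxoprop-1-en-1-yl acetate F2. F2 is combined with furan 11 under Et2AlCl (1.4 equiv, CH2Cl2, −78 °C), where the aluminium chelate should expose the Si face of the α-carbon anti to the benzyl group. The endo adduct, the benzyl-oxazolidinone analogue of the cycloadduct F3, is a diastereomer that can be purified by chromatography or crystallisation. It is reduced with LiBH4/MeOH as in step 9, and the route is rejoined at 17.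

2. Step 5. The acetylide may deprotonate C5 of the tetronate instead of adding to the carbonyl, which only returns the starting materials. Fallback: that acidity is used. The fallback sets out from 9, which is converted with KHMDS (KN(SiMe3)2) and PhNTf2 (THF, −78 °C) into 4-methoxy-5-methylfuran-2-yl trifluoromethanesulfonate F4. F4 is coupled with alkyne 7 under Sonogashira conditions (Pd(PPh3)4 as the zerovalent palladium catalyst, CuI, i-Pr2NH, THF, rt), and the route is rejoined at 11.

3. Step 9. Hydride may also attack the C8 acetate (over-reduction), which would leave two hydroxyl groups able to close a pyran in step 11. Fallback: the two oxygens are told apart by protection. The fallback sets out from 16, which is reduced exhaustively (LiBH4, excess, THF, 0 °C) to the diol (1R,4S,5R,6R)-4-[(3E,5E,7S)-5,7-dimethylnona-3,5-dien-1-yn-1-yl]-5-(hydroxymethyl)-2-methoxy-1-methyl-7-oxabicyclo[2.2.1]hept-2-en-6-ol F5. The primary hydroxyl is silylated (TBSCl, imidazole, CH2Cl2) to the mono-silyl ether F6. The secondary C8 hydroxyl is acetylated (Ac2O, DMAP, pyridine) to the silyl ether acetate F7. The silyl group is removed (Bu4NF buffered with AcOH, THF, 0 °C), and the route is rejoined at 17.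

**Further compounds**
F1 | step 8 | (S)-4-benzyl-3-(prop-2-ynoyl)oxazolidin-2-one | C#CC(=O)N1[C@@H](Cc2ccccc2)COC1=O
F2 | step 8 | (E)-3-[(S)-4-benzyl-2-oxooxazolidin-3-yl]-3-oxoprop-1-en-1-yl acetate | CC(=O)O/C=C/C(=O)N1[C@@H](Cc2ccccc2)COC1=O
F3 | step 8 | (S)-4-benzyl-3-{[(1R,4R,5R,6R)-6-acetoxy-4-[(3E,5E,7S)-5,7-dimethylnona-3,5-dien-1-yn-1-yl]-2-methoxy-1-methyl-7-oxabicyclo[2.2.1]hept-2-en-5-yl]carbonyl}oxazolidin-2-one | CC[C@H](C)/C=C(C)/C=C/C#C[C@]12C=C(OC)[C@](C)(O1)[C@H](OC(C)=O)[C@H]2C(=O)N3[C@@H](Cc4ccccc4)COC3=O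
F4 | step 5 | 4-methoxy-5-methylfuran-2-yl trifluoromethanesulfonate | COc1cc(OS(=O)(=O)C(F)(F)F)oc1C
F5 | step 9 | (1R,4S,5R,6R)-4-[(3E,5E,7S)-5,7-dimethylnona-3,5-dien-1-yn-1-yl]-5-(hydroxymethyl)-2-methoxy-1-methyl-7-oxabicyclo[2.2.1]hept-2-en-6-ol | CC[C@H](C)/C=C(C)/C=C/C#C[C@]12C=C(OC)[C@](C)(O1)[C@H](O)[C@H]2CO
F6 | step 9 | (1R,4S,5R,6R)-5-{[(tert-butyldimethylsilyl)oxy]methyl}-4-[(3E,5E,7S)-5,7-dimethylnona-3,5-dien-1-yn-1-yl]-2-methoxy-1-methyl-7-oxabicyclo[2.2.1]hept-2-en-6-ol | CC[C@H](C)/C=C(C)/C=C/C#C[C@]12C=C(OC)[C@](C)(O1)[C@H](O)[C@H]2CO[Si](C)(C)C(C)(C)C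
F7 | step 9 | (1R,4S,5R,6R)-5-{[(tert-butyldimethylsilyl)oxy]methyl}-4-[(3E,5E,7S)-5,7-dimethylnona-3,5-dien-1-yn-1-yl]-2-methoxy-1-methyl-7-oxabicyclo[2.2.1]hept-2-en-6-yl acetate | CC[C@H](C)/C=C(C)/C=C/C#C[C@]12C=C(OC)[C@](C)(O1)[C@H](OC(C)=O)[C@H]2CO[Si](C)(C)C(C)(C)C
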